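**Retrosynthetic overview**
1. Target ⇐ resolved tris(allyl carbonate) (neutral Pd(PPh3)4/Bu3SnH deallylation) ⇐ racemic lactol ⇐ BCl3 demethylation of the tri-O-methyl depsidone.
2. Dioxepinone ring (formed last) ⇐ lactonisation of the ring A acid onto the ring B 5-OH ⇐ diaryl ether ⇐ SNAr of a ring B phenol on a ring A fluoride flanked by CHO and CO2Bn.
3. Ring B carbocycle (formed first) ⇐ aromatisation of a cyclohexane-1,3-dione ⇐ key C–C bond: intermolecular Michael addition of ethyl acetoacetate to ethyl (E)-4,4-dimethoxybut-2-enoate, then Dieckmann (Claisen) closure. The acceptor brings the future lactol carbon, the donor the future lactone carbonyl.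
4. Ring B is then closed to the phthalide methyl pseudo-ester; its 4-OH comes from formylation/Baeyer–Villiger and its 6-CHO from Rieche formylation.
5. Ring A fluoride ⇐ 3,5-difluorotoluene by ortho-lithiation/formylation, SNAr with methoxide, bromination and alkoxycarbonylation.

Assumption: the lactol carbon is the only stereocentre and epimerises in the free lactol (ring–chain tautomerism), so it is fixed and resolved as a stable carbonate and released last under cold, weakly acidic conditions; the product is kept cold and stored as a solid.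

**Step 1**
Reactants: 1 2,2-dimethoxyacetaldehyde (60% aqueous solution); 2 triethyl phosphonoacetate
Product: 3 ethyl (E)-4,4-dimethoxybut-2-enoate
Conditions: K2CO3, H2O, rt
Reagents that add atoms: none
Why: Horner–Wadsworth–Emmons olefination of a reactive, non-enolisable aldehyde gives the (E)-enoate almost exclusively.

**Step 2**
Reactants: 3 ethyl (E)-4,4-dimethoxybut-2-enoate; 4 ethyl acetoacetate
Product: 6 ethyl 6-(dimethoxymethyl)-2,4-dioxocyclohexane-1-carboxylate (diastereomer/enol mixture), via Michael adduct 5 (not isolated)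
Conditions: NaOEt (1.1 equiv), EtOH, reflux; then AcOH, 0 °C
Reagents that add atoms: none
Why: Intermolecular Michael addition of the acetoacetate enolate joins the two fragments, and the acetyl methyl then closes the ring by Dieckmann (Claisen) condensation, driven by the stabilised 1,3-dione enolate; the two sp3 centres are removed by aromatisation in the next step.

**Step 3**
Reactants: 6 ethyl 6-(dimethoxymethyl)-2,4-dioxocyclohexane-1-carboxylate
Product: 8 ethyl 2-formyl-4,6-dihydroxybenzoate, via acetal phenol 7 (not isolated)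
Conditions: Br2 (1.0 equiv), DMF, 0 °C then 80 °C; then 1 M aq. HCl, THF, rt
Reagents that add atoms: water, O
Why: α-Bromination of the dione enol and thermal loss of two HBr aromatises the ring to the resorcinol (dehydrogenative aromatisation), and the benzylic acetal is hydrolysed on acidic work-up.

**Step 4**
Reactants: 8 ethyl 2-formyl-4,6-dihydroxybenzoate
Product: 9 5,7-dihydroxy-3-methoxy-2-benzofuran-1(3H)-one (racemic)
Conditions: MeOH, H2SO4 (cat.), reflux
Reagents that add atoms: methanol, CO
Why: Acid-catalysed hemiacetal formation and five-membered lactonisation onto the ortho ester (pseudo-ester formation of a 2-formylbenzoate) expels ethanol; the acetal carbon is racemic and serves only as a protecting group.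

**Step 5**
Reactants: 9 5,7-dihydroxy-3-methoxy-2-benzofuran-1(3H)-one
Product: 10 5-(benzyloxy)-7-hydroxy-3-methoxy-2-benzofuran-1(3H)-one (racemic)
Conditions: BnBr (1.05 equiv), K2CO3 (1.1 equiv), acetone, reflux
Reagents that add atoms: benzyl bromide, BrCc1ccccc1
Why: Williamson etherification is selective for the 5-OH because the 7-OH is hydrogen-bonded to the lactone carbonyl and much less nucleophilic.

**Step 6**
Reactants: 10 5-(benzyloxy)-7-hydroxy-3-methoxy-2-benzofuran-1(3H)-one
Product: 11 5-(benzyloxy)-3,7-dimethoxy-2-benzofuran-1(3H)-one (racemic)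
Conditions: MeI (3 equiv), K2CO3, DMF, 40 °C
Reagents that add atoms: iodomethane, CI
Why: Williamson methylation of the remaining chelated phenol under more forcing conditions.

**Step 7**
Reactants: 11 5-(benzyloxy)-3,7-dimethoxy-2-benzofuran-1(3H)-one
Product: 12 5-(benzyloxy)-3,7-dimethoxy-1-oxo-1,3-dihydro-2-benzofuran-4-carbaldehyde (racemic)
Conditions: POCl3 (1.5 equiv), DMF, 0 → 60 °C; then ice-water
Reagents that add atoms: N,N-dimethylformamide, CN(C)C=O; water, O
Why: Vilsmeier–Haack formylation goes to C-4 (para to the 7-OMe, ortho to the 5-OBn) rather than to the more hindered C-6 between two alkoxy groups.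

**Step 8**
Reactants: 12 5-(benzyloxy)-3,7-dimethoxy-1-oxo-1,3-dihydro-2-benzofuran-4-carbaldehyde
Product: 14 5-(benzyloxy)-4-hydroxy-3,7-dimethoxy-2-benzofuran-1(3H)-one (racemic), via aryl formate 13 (not isolated)
Conditions: mCPBA (1.3 equiv), CH2Cl2, 0 °C → rt; then MeOH, HCl (cat.), rt
Reagents that add atoms: mCPBA, OOC(=O)c1cccc(Cl)c1
Why: Baeyer–Villiger (Dakin-type) oxidation of the electron-rich aryl aldehyde proceeds with aryl migration to the formate, which acidic methanolysis cleaves without changing the methyl pseudo-ester.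

**Step 9**
Reactants: 14 5-(benzyloxy)-4-hydroxy-3,7-dimethoxy-2-benzofuran-1(3H)-one
Product: 15 5-(benzyloxy)-4-hydroxy-3,7-dimethoxy-1-oxo-1,3-dihydro-2-benzofuran-6-carbaldehyde (racemic)
Conditions: Cl2CHOMe (1.5 equiv), TiCl4 (2.2 equiv), CH2Cl2, −78 → −20 °C; then ice-cold aq. NaHCO3
Reagents that add atoms: dichloromethyl methyl ether, COC(Cl)Cl; water, O
Why: Rieche formylation (electrophilic aromatic substitution) can only occur at C-6, the single free ring position, which is activated by two ortho alkoxy groups; low temperature spares the benzyl ether and the pseudo-ester.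

**Step 10**
Reactants: 16 3,5-difluorotoluene
Product: 18 2,6-difluoro-4-methylbenzaldehyde, via aryllithium 17 (not isolated)
Conditions: n-BuLi (1.05 equiv), THF, −78 °C; then DMF, −78 → 0 °C; aq. HCl
Reagents that add atoms: N,N-dimethylformamide, CN(C)C=O
Why: Directed ortho-metalation at the most acidic C–H between the two fluorines, then formylation of the aryllithium with DMF.

**Step 11**
Reactants: 18 2,6-difluoro-4-methylbenzaldehyde
Product: 19 2-fluoro-6-methoxy-4-methylbenzaldehyde
Conditions: NaOMe (1.05 equiv), MeOH, 0 → 50 °C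
Reagents that add atoms: sodium methoxide, C[O-].[Na+]
Why: SNAr of one fluoride activated by the ortho formyl group; the methoxy group introduced deactivates the ring, so substitution stops at the mono stage.

**Step 12**
Reactants: 19 2-fluoro-6-methoxy-4-methylbenzaldehyde
Product: 20 3-bromo-2-fluoro-6-methoxy-4-methylbenzaldehyde
Conditions: NBS (1.05 equiv), DMF, rt
Reagents that add atoms: N-bromosuccinimide, O=C1CCC(=O)N1Br
Why: Electrophilic bromination goes para to the methoxy group, at the position that is also ortho to F and CH3 and meta to the formyl group.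

**Step 13**
Reactants: 20 3-bromo-2-fluoro-6-methoxy-4-methylbenzaldehyde
Product: 21 benzyl 2-fluoro-3-formyl-4-methoxy-6-methylbenzoate
Conditions: CO (1 atm), BnOH (1.5 equiv), Pd(OAc)2 (3 mol %), Xantphos (3 mol %), Et3N (2 equiv), toluene, 80 °C
Reagents that add atoms: carbon monoxide, [C-]#[O+]; benzyl alcohol, OCc1ccccc1
Why: Palladium-catalysed alkoxycarbonylation of the aryl bromide with a wide-bite-angle ligand; the weak amine base and limited benzyl alcohol keep SNAr at the activated fluoride in check.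

**Step 14**
Reactants: 15 5-(benzyloxy)-4-hydroxy-3,7-dimethoxy-1-oxo-1,3-dihydro-2-benzofuran-6-carbaldehyde; 21 benzyl 2-fluoro-3-formyl-4-methoxy-6-methylbenzoate
Product: 22 benzyl 2-{[5-(benzyloxy)-6-formyl-3,7-dimethoxy-1-oxo-1,3-dihydro-2-benzofuran-4-yl]oxy}-3-formyl-4-methoxy-6-methylbenzoate (racemic)
Conditions: K2CO3 (1.5 equiv), DMF, 60 °C, N2
Reagents that add atoms: none
Why: SNAr: the fluoride flanked by formyl and ester groups is strongly activated and is displaced by the ring B phenoxide, whose neighbouring oxygen is benzylated so that no Smiles rearrangement can occur.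

**Step 15**
Reactants: 22 the diaryl ether benzyl ester
Product: 23 2-[(6-formyl-5-hydroxy-3,7-dimethoxy-1-oxo-1,3-dihydro-2-benzofuran-4-yl)oxy]-3-formyl-4-methoxy-6-methylbenzoic acid (racemic)
Conditions: H2 (1 atm), Pd/C (10 wt %), EtOAc, rt, stopped after 2 equiv H2
Reagents that add atoms: none
Why: Hydrogenolysis cleaves only the benzyl ester and the benzyl ether; the chelated aryl aldehydes and the methyl pseudo-ester survive under neutral conditions at 1 atm.

**Step 16**
Reactants: 23 the seco hydroxy acid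
Product: 24 1,4,10-trimethoxy-8-methyl-3,7-dioxo-1,3-dihydro-7H-isobenzofuro[4,5-b][1,4]benzodioxepine-5,11-dicarbaldehyde (racemic)
Conditions: DCC (1.5 equiv), CH2Cl2 (0.005 M), rt
Reagents that add atoms: none
Why: Carbodiimide-mediated lactonisation closes the seven-membered dioxepinone; only the 5-OH of ring B is free, and the base-free conditions avoid a Smiles rearrangement of the 2-hydroxy diaryl ether.

**Step 17**
Reactants: 24 the tri-O-methyl depsidone
Product: 25 1,4,10-trihydroxy-8-methyl-3,7-dioxo-1,3-dihydro-7H-isobenzofuro[4,5-b][1,4]benzodioxepine-5,11-dicarbaldehyde (racemic)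
Conditions: BCl3 (8 equiv), CH2Cl2, −78 → 0 °C; then H2O/THF, 0 °C
Reagents that add atoms: water, O
Why: Chelation-assisted Lewis-acid ether cleavage removes the two methyl ethers ortho to carbonyl groups and ionises the pseudo-ester, which water converts into the lactol (racemic and freely epimerising).

**Step 18**
Reactants: 25 the racemic lactol
Product: 26 triallyl tricarbonate of 25, with allyl carbonates on O-1 (acetal), O-4 and O-10 (racemic)
Conditions: allyl chloroformate (6 equiv), pyridine, DMAP (cat.), CH2Cl2, 0 °C → rt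
Reagents that add atoms: allyl chloroformate, C=CCOC(Cl)=O
Why: Acylation of the two phenols and of the ring (lactol) tautomer by nucleophilic catalysis gives a neutral carbonate in which the acetal carbon is configurationally fixed.

**Step 19**
Reactants: 26 the racemic tris(allyl carbonate)
Product: 27 (1R)-tris(allyl carbonate)
Conditions: preparative HPLC on immobilised amylose tris(3,5-dimethylphenylcarbamate), heptane/i-PrOH, 20 °C
Reagents that add atoms: none
Why: Resolution by chiral-phase chromatography sets the stereocentre; the (1R)-carbonate has the spatial arrangement of the (1S)-lactol because the carbonate oxygen now outranks the lactone oxygen, and the (1S)-carbonate is recycled by deallylation to racemic 25.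

**Step 20**
Reactants: 27 the (1R)-tris(allyl carbonate)
Product: 28 (1S)-1,4,10-trihydroxy-8-methyl-3,7-dioxo-1,3-dihydro-7H-isobenzofuro[4,5-b][1,4]benzodioxepine-5,11-dicarbaldehyde
Conditions: Pd(PPh3)4 (5 mol %), Bu3SnH (3.3 equiv), AcOH (7 equiv), CH2Cl2, 0 °C, 15 min; precipitation with cold heptane
Reagents that add atoms: none
Why: Palladium-catalysed hydrostannolytic deallylation (Tsuji–Trost ionisation with hydride capture) cleaves only O–allyl bonds, and the acetic acid buffer lets the carbonic acids lose CO2 without forming the hemiacetal alkoxide, so the C–O bonds at the stereocentre are untouched and the (S)-configuration is retained.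

**Compound list**
1 | 2,2-dimethoxyacetaldehyde | COC(OC)C=O | starting material
2 | triethyl phosphonoacetate | CCOC(=O)CP(=O)(OCC)OCC | starting material
3 | ethyl (E)-4,4-dimethoxybut-2-enoate | CCOC(=O)/C=C/C(OC)OC | intermediate
4 | ethyl acetoacetate | CCOC(=O)CC(C)=O | starting material
5 | diethyl 2-acetyl-3-(dimethoxymethyl)pentanedioate (Michael adduct, diastereomer mixture, not isolated) | CCOC(=O)CC(C(OC)OC)C(C(C)=O)C(=O)OCC | intermediate
6 | ethyl 6-(dimethoxymethyl)-2,4-dioxocyclohexane-1-carboxylate (diastereomer/enol mixture) | CCOC(=O)C1C(C(OC)OC)CC(=O)CC1=O | intermediate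
7 | ethyl 2-(dimethoxymethyl)-4,6-dihydroxybenzoate (not isolated) | CCOC(=O)c1c(O)cc(O)cc1C(OC)OC | intermediate
8 | ethyl 2-formyl-4,6-dihydroxybenzoate | CCOC(=O)c1c(O)cc(O)cc1C=O | intermediate
9 | 5,7-dihydroxy-3-methoxy-2-benzofuran-1(3H)-one (racemic) | COC1OC(=O)c2c(O)cc(O)cc21 | intermediate
10 | 5-(benzyloxy)-7-hydroxy-3-methoxy-2-benzofuran-1(3H)-one (racemic) | COC1OC(=O)c2c(O)cc(OCc3ccccc3)cc21 | intermediate
11 | 5-(benzyloxy)-3,7-dimethoxy-2-benzofuran-1(3H)-one (racemic) | COC1OC(=O)c2c(OC)cc(OCc3ccccc3)cc21 | intermediate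
12 | 5-(benzyloxy)-3,7-dimethoxy-1-oxo-1,3-dihydro-2-benzofuran-4-carbaldehyde (racemic) | COC1OC(=O)c2c(OC)cc(OCc3ccccc3)c(C=O)c21 | intermediate
13 | 5-(benzyloxy)-3,7-dimethoxy-1-oxo-1,3-dihydro-2-benzofuran-4-yl formate (racemic, not isolated) | COC1OC(=O)c2c(OC)cc(OCc3ccccc3)c(OC=O)c21 | intermediate
14 | 5-(benzyloxy)-4-hydroxy-3,7-dimethoxy-2-benzofuran-1(3H)-one (racemic) | COC1OC(=O)c2c(OC)cc(OCc3ccccc3)c(O)c21 | intermediate
15 | 5-(benzyloxy)-4-hydroxy-3,7-dimethoxy-1-oxo-1,3-dihydro-2-benzofuran-6-carbaldehyde (racemic) | COC1OC(=O)c2c(OC)c(C=O)c(OCc3ccccc3)c(O)c21 | intermediate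
16 | 3,5-difluorotoluene | Cc1cc(F)cc(F)c1 | starting material
17 | (2,6-difluoro-4-methylphenyl)lithium (not isolated) | [Li]c1c(F)cc(C)cc1F | intermediate
18 | 2,6-difluoro-4-methylbenzaldehyde | Cc1cc(F)c(C=O)c(F)c1 | intermediate
19 | 2-fluoro-6-methoxy-4-methylbenzaldehyde | COc1cc(C)cc(F)c1C=O | intermediate
20 | 3-bromo-2-fluoro-6-methoxy-4-methylbenzaldehyde | COc1cc(C)c(Br)c(F)c1C=O | intermediate
21 | benzyl 2-fluoro-3-formyl-4-methoxy-6-methylbenzoate | COc1cc(C)c(C(=O)OCc2ccccc2)c(F)c1C=O | intermediate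
22 | benzyl 2-{[5-(benzyloxy)-6-formyl-3,7-dimethoxy-1-oxo-1,3-dihydro-2-benzofuran-4-yl]oxy}-3-formyl-4-methoxy-6-methylbenzoate (racemic) | COc1cc(C)c(C(=O)OCc2ccccc2)c(Oc3c(OCc5ccccc5)c(C=O)c(OC)c4C(=O)OC(OC)c34)c1C=O | intermediate
23 | 2-[(6-formyl-5-hydroxy-3,7-dimethoxy-1-oxo-1,3-dihydro-2-benzofuran-4-yl)oxy]-3-formyl-4-methoxy-6-methylbenzoic acid (racemic) | COc1cc(C)c(C(=O)O)c(Oc2c(O)c(C=O)c(OC)c3C(=O)OC(OC)c23)c1C=O | intermediate
24 | 1,4,10-trimethoxy-8-methyl-3,7-dioxo-1,3-dihydro-7H-isobenzofuro[4,5-b][1,4]benzodioxepine-5,11-dicarbaldehyde (racemic) | Cc1cc(OC)c(C=O)c2c1C(=O)Oc1c(C=O)c(OC)c3c(c1O2)C(OC)OC3=O | intermediate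
25 | 1,4,10-trihydroxy-8-methyl-3,7-dioxo-1,3-dihydro-7H-isobenzofuro[4,5-b][1,4]benzodioxepine-5,11-dicarbaldehyde (racemic lactol) | Cc1cc(O)c(C=O)c2c1C(=O)Oc1c(C=O)c(O)c3c(c1O2)C(O)OC3=O | intermediate
26 | 5,11-diformyl-8-methyl-3,7-dioxo-1,3-dihydro-7H-isobenzofuro[4,5-b][1,4]benzodioxepine-1,4,10-triyl triallyl tricarbonate (racemic) | Cc1cc(OC(=O)OCC=C)c(C=O)c2c1C(=O)Oc1c(C=O)c(OC(=O)OCC=C)c3c(c1O2)C(OC(=O)OCC=C)OC3=O | intermediate
27 | (1R)-5,11-diformyl-8-methyl-3,7-dioxo-1,3-dihydro-7H-isobenzofuro[4,5-b][1,4]benzodioxepine-1,4,10-triyl triallyl tricarbonate | Cc1cc(OC(=O)OCC=C)c(C=O)c2c1C(=O)Oc1c(C=O)c(OC(=O)OCC=C)c3c(c1O2)[C@@H](OC(=O)OCC=C)OC3=O | intermediate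
28 | (1S)-1,4,10-trihydroxy-8-methyl-3,7-dioxo-1,3-dihydro-7H-isobenzofuro[4,5-b][1,4]benzodioxepine-5,11-dicarbaldehyde | Cc1cc(O)c(C=O)c2c1C(=O)Oc1c(C=O)c(O)c3c(c1O2)[C@@H](O)OC3=O | target

**Totals and risks**
Total step count: 20. Longest linear sequence: 16 steps (steps 1–9, then 14–20); the ring A branch (steps 10–13) is 4 steps.

The three steps most likely to fail:

Step 9 (Rieche formylation). TiCl4 may strip the benzyl ether or the pseudo-ester methoxy group before formylation of the hindered C-6 is complete. The fallback sets out from 14 and avoids a Lewis acid: NBS in MeCN at 0 °C brominates the only free ring position to give the 6-bromo phenol F1; Stille coupling with tributyl(vinyl)stannane (Pd(PPh3)4, toluene, 90 °C, no base) gives the 6-vinyl phenol F2; Lemieux–Johnson cleavage (K2OsO4·2H2O cat., NaIO4, 2,6-lutidine, dioxane/H2O) comes back to the route at 15.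

Step 14 (SNAr to a tetra-ortho-substituted diaryl ether). The doubly flanked fluoride 21 and the hindered phenoxide of 15 may not combine. The fallback sets out from 15 and 19 and makes the ether bond before the ring A ester is in place: SNAr of 15 on the less hindered fluoroaldehyde 19 (K2CO3, DMF, 110 °C) gives the diaryl ether aldehyde F3; NBS in DMF brominates ring A para to its methoxy group (ring B has no free position, though some attack at the other free ring A position is possible) to give the bromide F4; the Pd(OAc)2/Xantphos benzyloxycarbonylation of step 13 comes back to the route at 22.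

Step 20 (release of the lactol). The tin hydride/palladium conditions may erode enantiomeric purity or touch a formyl group. The fallback sets out from 25 and switches to pure acidolysis: Boc2O with DMAP (cat.) in CH2Cl2 gives the racemic tris(tert-butyl carbonate) F5; the same chiral-phase separation gives its (1R)-enantiomer F6; TFA/CH2Cl2 (1:4) at 0 °C, which loses isobutene and CO2 without any anionic intermediate, comes back to the route at 28.

**Further compounds**
F1 | step 9 | 5-(benzyloxy)-6-bromo-4-hydroxy-3,7-dimethoxy-2-benzofuran-1(3H)-one (racemic) | COC1OC(=O)c2c(OC)c(Br)c(OCc3ccccc3)c(O)c21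
F2 | step 9 | 5-(benzyloxy)-6-ethenyl-4-hydroxy-3,7-dimethoxy-2-benzofuran-1(3H)-one (racemic) | COC1OC(=O)c2c(OC)c(C=C)c(OCc3ccccc3)c(O)c21
F3 | step 14 | 5-(benzyloxy)-4-(2-formyl-3-methoxy-5-methylphenoxy)-3,7-dimethoxy-1-oxo-1,3-dihydro-2-benzofuran-6-carbaldehyde (racemic) | COc1cc(C)cc(Oc2c(OCc3ccccc3)c(C=O)c(OC)c3C(=O)OC(OC)c23)c1C=O
F4 | step 14 | 5-(benzyloxy)-4-(2-bromo-6-formyl-5-methoxy-3-methylphenoxy)-3,7-dimethoxy-1-oxo-1,3-dihydro-2-benzofuran-6-carbaldehyde (racemic) | COc1cc(C)c(Br)c(Oc2c(OCc3ccccc3)c(C=O)c(OC)c3C(=O)OC(OC)c23)c1C=O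
F5 | step 20 | 5,11-diformyl-8-methyl-3,7-dioxo-1,3-dihydro-7H-isobenzofuro[4,5-b][1,4]benzodioxepine-1,4,10-triyl tri-tert-butyl tricarbonate (racemic) | Cc1cc(OC(=O)OC(C)(C)C)c(C=O)c2c1C(=O)Oc1c(C=O)c(OC(=O)OC(C)(C)C)c3c(c1O2)C(OC(=O)OC(C)(C)C)OC3=O
F6 | step 20 | (1R)-5,11-diformyl-8-methyl-3,7-dioxo-1,3-dihydro-7H-isobenzofuro[4,5-b][1,4]benzodioxepine-1,4,10-triyl tri-tert-butyl tricarbonate | Cc1cc(OC(=O)OC(C)(C)C)c(C=O)c2c1C(=O)Oc1c(C=O)c(OC(=O)OC(C)(C)C)c3c(c1O2)[C@@H](OC(=O)OC(C)(C)C)OC3=O
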